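## Retrosynthetic overview

1. The last step is fluoride removal of three silyl ethers; no other protecting groups are carried.
2. Ring C (the oxygen ring of the flavan) is cut at O1–C2 and C3–C4: an enantioselective oxa-[4+2] between a ring A ortho-quinone methide and a ring B styrene sets C2 (proposed new step).
3. Fragment A comes from 2,4-dihydroxybenzaldehyde; the 1,1-dimethylallyl group is placed by aromatic Claisen rearrangement of the 4-O-prenyl ether.
4. Fragment B comes from 2-bromo-4,5-dihydroxybenzaldehyde; ring D (the dimethylpyran on ring B) is built by propargyl ether Claisen/electrocyclisation, and its carbinol centre by Jacobsen epoxidation and benzylic hydride opening; Br becomes prenyl, CHO becomes vinyl.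
5. Order of ring formation: rings A and B are bought, ring D is formed first, ring C last.

Assumption: 2-bromo-4,5-dihydroxybenzaldehyde is taken as a catalogue compound, and the (R)-acid in step 15 is taken to give 2R (if the first run shows the opposite sense, the (S)-acid is used).

Abbreviations: TBS = tert-butyldimethylsilyl, TIPS = triisopropylsilyl.

## Route

**Fragment A**

Step 1
Reactants: 1 2,4-dihydroxybenzaldehyde; 2 1-bromo-3-methylbut-2-ene (prenyl bromide)
Product: 3 2-hydroxy-4-(3-methylbut-2-enyloxy)benzaldehyde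
Conditions: K2CO3 (1.1 equiv), acetone, reflux
Reagents that add atoms: none
Why: Williamson ether synthesis, in which the 2-OH is tied up in a hydrogen bond to the formyl group so that only the free, more acidic 4-OH is alkylated.

Step 2
Reactants: 3 2-hydroxy-4-(3-methylbut-2-enyloxy)benzaldehyde
Product: 4 2-formyl-5-(3-methylbut-2-enyloxy)phenyl acetate
Conditions: Ac2O, Et3N, 4-(dimethylamino)pyridine (5 mol%), CH2Cl2, 0 °C to rt
Reagents that add atoms: acetic anhydride, CC(=O)OC(C)=O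
Why: Nucleophile-catalysed O-acylation caps the chelated phenol, which removes the hydrogen-bond bond fixation that would steer the coming Claisen shift to C3.

Step 3
Reactants: 4 2-formyl-5-(3-methylbut-2-enyloxy)phenyl acetate
Product: 6 2-formyl-5-hydroxy-4-(2-methylbut-3-en-2-yl)phenyl acetate, via Claisen dienone 5 (not isolated)
Conditions: Eu(fod)3 [europium tris(6,6,7,7,8,8,8-heptafluoro-2,2-dimethyl-3,5-octanedionate), C30H30EuF21O6] (10 mol%), toluene, 100 °C
Reagents that add atoms: none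
Why: Lewis-acid-accelerated aromatic Claisen rearrangement ([3,3] with allylic inversion) delivers the tertiary carbon to C5, the ortho position not wedged between two oxygens, and dienone 5 tautomerises to the phenol.

Step 4
Reactants: 6 2-formyl-5-hydroxy-4-(2-methylbut-3-en-2-yl)phenyl acetate
Product: 7 5-(TBSO)-2-formyl-4-(2-methylbut-3-en-2-yl)phenyl acetate
Conditions: TBSOTf, 2,6-lutidine, CH2Cl2, 0 °C
Reagents that add atoms: tert-butyldimethylsilyl triflate, CC(C)(C)[Si](C)(C)OS(=O)(=O)C(F)(F)F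
Why: Silyl triflate silylation is reactive enough for the phenol next to the quaternary carbon, and the hindered aryl silyl ether later blocks the para-quinone methide pathway.

Step 5
Reactants: 7 5-(TBSO)-2-formyl-4-(2-methylbut-3-en-2-yl)phenyl acetate
Product: 8 5-(TBSO)-2-(hydroxymethyl)-4-(2-methylbut-3-en-2-yl)phenol
Conditions: i-Bu2AlH (4 equiv), CH2Cl2, −78 to 0 °C; aq. KNaC4H4O6
Reagents that add atoms: none
Why: Hydride reduction in which i-Bu2AlH reduces the aldehyde to the benzylic alcohol and cleaves the aryl acetate in the same flask, while the hindered aryl silyl ether and the alkene are inert.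

**Fragment B**

Step 6
Reactants: 9 2-bromo-4,5-dihydroxybenzaldehyde; 10 3-chloro-3-methylbut-1-yne
Product: 11 2-bromo-5-hydroxy-4-(2-methylbut-3-yn-2-yloxy)benzaldehyde
Conditions: K2CO3 (1.05 equiv), KI (20 mol%), DMF, 60 °C, N2
Reagents that add atoms: none
Why: Phenol O-alkylation in which the 4-OH para to the formyl group is the more acidic one, so one equivalent of base forms and alkylates that phenoxide selectively.

Step 7
Reactants: 11 2-bromo-5-hydroxy-4-(2-methylbut-3-yn-2-yloxy)benzaldehyde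
Product: 12 2-bromo-4-(2-methylbut-3-yn-2-yloxy)-5-(TIPSO)benzaldehyde
Conditions: TIPSCl, imidazole, DMF, rt
Reagents that add atoms: chlorotriisopropylsilane, CC(C)[Si](Cl)(C(C)C)C(C)C
Why: Standard imidazole-mediated silylation gives an aryl TIPS ether that withstands the heat, bleach, hydride and base of the following steps.

Step 8
Reactants: 12 2-bromo-4-(2-methylbut-3-yn-2-yloxy)-5-(TIPSO)benzaldehyde
Product: 14 5-bromo-2,2-dimethyl-8-(TIPSO)-2H-chromene-6-carbaldehyde, via allenylphenol 13 (not isolated)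
Conditions: PhNEt2, 190 °C
Reagents that add atoms: none
Why: Propargyl Claisen rearrangement to the only free ortho carbon gives allenylphenol 13, which closes ring D by 1,5-hydrogen shift and oxa-6π electrocyclisation.

Step 9
Reactants: 14 5-bromo-2,2-dimethyl-8-(TIPSO)-2H-chromene-6-carbaldehyde
Product: 15 (3S,4S)-5-bromo-3,4-epoxy-2,2-dimethyl-8-(TIPSO)chroman-6-carbaldehyde
Conditions: (S,S)-Jacobsen catalyst [(S,S)-N,N'-bis(3,5-di-tert-butylsalicylidene)-1,2-cyclohexanediaminomanganese chloride, C36H52ClMnN2O2] (4 mol%), NaOCl (aq, pH 11.3), 4-phenylpyridine N-oxide, CH2Cl2, 0 °C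
Reagents that add atoms: sodium hypochlorite, [Na+].[O-]Cl
Why: Jacobsen–Katsuki epoxidation, for which 2,2-dimethylchromenes are the best substrate class; the (S,S) complex gives the (3S,4S) oxide and so fixes the carbinol centre of ring D.

Step 10
Reactants: 15 (3S,4S)-5-bromo-3,4-epoxy-2,2-dimethyl-8-(TIPSO)chroman-6-carbaldehyde
Product: 17 (3S)-5-bromo-6-(hydroxymethyl)-2,2-dimethyl-8-(TIPSO)chroman-3-ol, via epoxy alcohol 16 (not isolated)
Conditions: LiAlH4, THF, 0 °C to rt
Reagents that add atoms: none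
Why: Hydride reduction in which the aldehyde goes first and the oxirane is then opened by SN2 attack at benzylic C4 (C3 is neopentyl), so the C3–O bond is never broken and 3S is kept.

Step 11
Reactants: 17 (3S)-5-bromo-6-(hydroxymethyl)-2,2-dimethyl-8-(TIPSO)chroman-3-ol
Product: 18 (3S)-5-bromo-3-hydroxy-2,2-dimethyl-8-(TIPSO)chroman-6-carbaldehyde
Conditions: MnO2, CH2Cl2, rt
Reagents that add atoms: none
Why: MnO2 oxidises only the benzylic primary alcohol and leaves the aliphatic secondary alcohol untouched.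

Step 12
Reactants: 18 (3S)-5-bromo-3-hydroxy-2,2-dimethyl-8-(TIPSO)chroman-6-carbaldehyde
Product: 19 (3S)-5-bromo-3-(TBSO)-2,2-dimethyl-8-(TIPSO)chroman-6-carbaldehyde
Conditions: TBSOTf, 2,6-lutidine, CH2Cl2, −78 to 0 °C
Reagents that add atoms: tert-butyldimethylsilyl triflate, CC(C)(C)[Si](C)(C)OS(=O)(=O)C(F)(F)F
Why: Silyl triflate silylation masks the hindered secondary alcohol so that it cannot add to the quinone methide in step 15.

Step 13
Reactants: 19 (3S)-5-bromo-3-(TBSO)-2,2-dimethyl-8-(TIPSO)chroman-6-carbaldehyde; 20 tributyl(3-methylbut-2-enyl)stannane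
Product: 21 (3S)-3-(TBSO)-2,2-dimethyl-5-(3-methylbut-2-enyl)-8-(TIPSO)chroman-6-carbaldehyde
Conditions: Pd(PPh3)4 (5 mol%), DMF, 95 °C
Reagents that add atoms: none
Why: Migita–Kosugi–Stille coupling in which the formyl-activated bromide adds to palladium and the allyl palladium intermediate eliminates at its less hindered primary end to give the linear prenyl group, the stannane being inert to the aldehyde.

Step 14
Reactants: 21 (3S)-3-(TBSO)-2,2-dimethyl-5-(3-methylbut-2-enyl)-8-(TIPSO)chroman-6-carbaldehyde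
Product: 22 (3S)-3-(TBSO)-6-ethenyl-2,2-dimethyl-5-(3-methylbut-2-enyl)-8-(TIPSO)chroman
Conditions: Ph3PCH3Br, KOtBu, THF, 0 °C to rt
Reagents that add atoms: methyltriphenylphosphonium bromide, C[P+](c1ccccc1)(c1ccccc1)c1ccccc1.[Br-]
Why: Wittig methylenation converts the aldehyde into the electron-rich styrene without touching the silyl ethers or the stereocentre.

**Union and deprotection**

Step 15
Reactants: 8 5-(TBSO)-2-(hydroxymethyl)-4-(2-methylbut-3-en-2-yl)phenol; 22 (3S)-3-(TBSO)-6-ethenyl-2,2-dimethyl-5-(3-methylbut-2-enyl)-8-(TIPSO)chroman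
Product: 24 (2R)-7-(TBSO)-2-[(3S)-3-(TBSO)-2,2-dimethyl-5-(3-methylbut-2-enyl)-8-(TIPSO)chroman-6-yl]-6-(2-methylbut-3-en-2-yl)chroman, via ortho-quinone methide 23 (not isolated)
Conditions: (R)-TRIP [(R)-3,3'-bis(2,4,6-triisopropylphenyl)-1,1'-binaphthyl-2,2'-diyl hydrogen phosphate, C50H57O4P] (10 mol%), 5 Å MS, PhCF3, −20 to 0 °C
Reagents that add atoms: none
Why: Proposed new method: the chiral phosphoric acid dehydrates the doubly oxygen-activated salicyl alcohol 8 to ortho-quinone methide 23 and holds it by hydrogen bonding in the chiral pocket, the 4-alkoxystyrene (the most nucleophilic alkene present) attacks the methide carbon through its terminal CH2 in an asynchronous inverse-electron-demand oxa-[4+2], and the developing para-alkoxybenzylic carbon is captured by the phosphate-bound phenolic oxygen on one face only, which closes ring C and sets C2 as R independently of the remote 3S centre; the closest known reaction type is the chiral-phosphoric-acid-catalysed [4+2] cycloaddition of methide-aryl ortho-quinone methides (from ortho-hydroxybenzhydrols) with styrenes and enol ethers, extended here to a methide-unsubstituted quinone methide and a hindered styrene without a hydrogen-bonding handle, so that C2 is the only new stereocentre.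

Step 16
Reactants: 24 (2R)-7-(TBSO)-2-[(3S)-3-(TBSO)-2,2-dimethyl-5-(3-methylbut-2-enyl)-8-(TIPSO)chroman-6-yl]-6-(2-methylbut-3-en-2-yl)chroman
Product: 25 (2R)-2-[(3S)-3,8-dihydroxy-2,2-dimethyl-5-(3-methylbut-2-enyl)chroman-6-yl]-6-(2-methylbut-3-en-2-yl)chroman-7-ol (CNP0323011.2)
Conditions: n-Bu4NF (4 equiv), AcOH (4 equiv), THF, 0 °C to rt
Reagents that add atoms: none
Why: Fluoride-driven Si–O cleavage removes both aryl silyl ethers and the secondary silyl ether under buffered, non-acidic conditions that leave the acid-labile 2-aryl benzylic ether, both alkenes and both stereocentres untouched.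

## Compound list

1 | 2,4-dihydroxybenzaldehyde | O=Cc1ccc(O)cc1O | starting material
2 | 1-bromo-3-methylbut-2-ene (prenyl bromide) | CC(C)=CCBr | starting material
3 | 2-hydroxy-4-(3-methylbut-2-enyloxy)benzaldehyde | O=Cc1ccc(OCC=C(C)C)cc1O | intermediate
4 | 2-formyl-5-(3-methylbut-2-enyloxy)phenyl acetate | CC(=O)Oc1cc(OCC=C(C)C)ccc1C=O | intermediate
5 | 3-acetoxy-4-formyl-6-(2-methylbut-3-en-2-yl)cyclohexa-2,4-dien-1-one (racemic, not isolated) | O=C1C=C(OC(C)=O)C(C=O)=CC1C(C)(C)C=C | intermediate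
6 | 2-formyl-5-hydroxy-4-(2-methylbut-3-en-2-yl)phenyl acetate | CC(=O)Oc1cc(O)c(C(C)(C)C=C)cc1C=O | intermediate
7 | 5-(tert-butyldimethylsilyloxy)-2-formyl-4-(2-methylbut-3-en-2-yl)phenyl acetate | CC(=O)Oc1cc(O[Si](C)(C)C(C)(C)C)c(C(C)(C)C=C)cc1C=O | intermediate
8 | 5-(tert-butyldimethylsilyloxy)-2-(hydroxymethyl)-4-(2-methylbut-3-en-2-yl)phenol | OCc1cc(C(C)(C)C=C)c(O[Si](C)(C)C(C)(C)C)cc1O | intermediate
9 | 2-bromo-4,5-dihydroxybenzaldehyde | O=Cc1cc(O)c(O)cc1Br | starting material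
10 | 3-chloro-3-methylbut-1-yne | C#CC(C)(C)Cl | starting material
11 | 2-bromo-5-hydroxy-4-(2-methylbut-3-yn-2-yloxy)benzaldehyde | O=Cc1cc(O)c(OC(C)(C)C#C)cc1Br | intermediate
12 | 2-bromo-4-(2-methylbut-3-yn-2-yloxy)-5-(triisopropylsilyloxy)benzaldehyde | O=Cc1cc(O[Si](C(C)C)(C(C)C)C(C)C)c(OC(C)(C)C#C)cc1Br | intermediate
13 | 2-bromo-4-hydroxy-3-(3-methylbuta-1,2-dienyl)-5-(triisopropylsilyloxy)benzaldehyde (not isolated) | O=Cc1cc(O[Si](C(C)C)(C(C)C)C(C)C)c(O)c(C=C=C(C)C)c1Br | intermediate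
14 | 5-bromo-2,2-dimethyl-8-(triisopropylsilyloxy)-2H-chromene-6-carbaldehyde | CC1(C)C=Cc2c(Br)c(C=O)cc(O[Si](C(C)C)(C(C)C)C(C)C)c2O1 | intermediate
15 | (3S,4S)-5-bromo-3,4-epoxy-2,2-dimethyl-8-(triisopropylsilyloxy)chroman-6-carbaldehyde | O=Cc1cc(O[Si](C(C)C)(C(C)C)C(C)C)c2c(c1Br)[C@@H]3O[C@@H]3C(C)(C)O2 | intermediate
16 | [(3S,4S)-5-bromo-3,4-epoxy-2,2-dimethyl-8-(triisopropylsilyloxy)chroman-6-yl]methanol (not isolated) | OCc1cc(O[Si](C(C)C)(C(C)C)C(C)C)c2c(c1Br)[C@@H]3O[C@@H]3C(C)(C)O2 | intermediate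
17 | (3S)-5-bromo-6-(hydroxymethyl)-2,2-dimethyl-8-(triisopropylsilyloxy)chroman-3-ol | OCc1cc(O[Si](C(C)C)(C(C)C)C(C)C)c2c(c1Br)C[C@H](O)C(C)(C)O2 | intermediate
18 | (3S)-5-bromo-3-hydroxy-2,2-dimethyl-8-(triisopropylsilyloxy)chroman-6-carbaldehyde | O=Cc1cc(O[Si](C(C)C)(C(C)C)C(C)C)c2c(c1Br)C[C@H](O)C(C)(C)O2 | intermediate
19 | (3S)-5-bromo-3-(tert-butyldimethylsilyloxy)-2,2-dimethyl-8-(triisopropylsilyloxy)chroman-6-carbaldehyde | O=Cc1cc(O[Si](C(C)C)(C(C)C)C(C)C)c2c(c1Br)C[C@H](O[Si](C)(C)C(C)(C)C)C(C)(C)O2 | intermediate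
20 | tributyl(3-methylbut-2-enyl)stannane | CC(C)=CC[Sn](CCCC)(CCCC)CCCC | starting material
21 | (3S)-3-(tert-butyldimethylsilyloxy)-2,2-dimethyl-5-(3-methylbut-2-enyl)-8-(triisopropylsilyloxy)chroman-6-carbaldehyde | O=Cc1cc(O[Si](C(C)C)(C(C)C)C(C)C)c2c(c1CC=C(C)C)C[C@H](O[Si](C)(C)C(C)(C)C)C(C)(C)O2 | intermediate
22 | (3S)-3-(tert-butyldimethylsilyloxy)-6-ethenyl-2,2-dimethyl-5-(3-methylbut-2-enyl)-8-(triisopropylsilyloxy)chroman | C=Cc1cc(O[Si](C(C)C)(C(C)C)C(C)C)c2c(c1CC=C(C)C)C[C@H](O[Si](C)(C)C(C)(C)C)C(C)(C)O2 | intermediate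
23 | 3-(tert-butyldimethylsilyloxy)-6-methylidene-4-(2-methylbut-3-en-2-yl)cyclohexa-2,4-dien-1-one (not isolated) | C=C1C=C(C(C)(C)C=C)C(O[Si](C)(C)C(C)(C)C)=CC1=O | intermediate
24 | (2R)-7-(tert-butyldimethylsilyloxy)-2-[(3S)-3-(tert-butyldimethylsilyloxy)-2,2-dimethyl-5-(3-methylbut-2-enyl)-8-(triisopropylsilyloxy)chroman-6-yl]-6-(2-methylbut-3-en-2-yl)chroman | C=CC(C)(C)c1cc2c(cc1O[Si](C)(C)C(C)(C)C)O[C@@H](c1cc(O[Si](C(C)C)(C(C)C)C(C)C)c3c(c1CC=C(C)C)C[C@H](O[Si](C)(C)C(C)(C)C)C(C)(C)O3)CC2 | intermediate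
25 | (2R)-2-[(3S)-3,8-dihydroxy-2,2-dimethyl-5-(3-methylbut-2-enyl)chroman-6-yl]-6-(2-methylbut-3-en-2-yl)chroman-7-ol | C=CC(C)(C)c1cc2c(cc1O)O[C@@H](c1cc(O)c3c(c1CC=C(C)C)C[C@H](O)C(C)(C)O3)CC2 | target

## Step count and risks

Total steps: 16 (fragment A 5, fragment B 9, union and deprotection 2).
Longest linear sequence: 11 steps (steps 6 to 16, from 9 to 25).

**Step 15 (proposed new step).** The acid may give low face selectivity with a styrene that has no hydrogen-bonding handle. It may also re-ionise the para-alkoxybenzylic ether of 24 and erode C2, let the quinone methide oligomerise, or let the benzylic cation be trapped by the ortho-prenyl alkene. The fallback uses known chemistry, sets out from styrene 22 and aldehyde 7, and comes back at 24. Tsuji–Wacker oxidation of 22 (PdCl2, CuCl, O2, DMF/H2O) gives the aryl methyl ketone F1. Its lithium enolate (LiN(SiMe3)2, THF, −78 °C) undergoes aldol condensation with 7, the ortho-acetate shifting to the aldolate oxygen and leaving as acetate, to give the (E)-2-hydroxyaryl enone F2. Conjugate reduction with [(Ph3P)CuH]6 in wet toluene gives the saturated ketone F3. Noyori transfer hydrogenation with RuCl[(S,S)-TsDPEN](p-cymene) in HCO2H/Et3N gives the (S)-benzylic alcohol F4. Mitsunobu cyclisation (PPh3, DIAD, THF, 0 °C) then closes ring C on the free phenol with inversion, giving 2R in 24.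

**Step 3 (aromatic Claisen).** The shift may go to C3, or the product may react on (abnormal Claisen, cyclisation of the new phenol onto the alkene). The fallback sets out from 1 and comes back at 8. Bromination of 1 (Br2, AcOH, rt) gives 5-bromo-2,4-dihydroxybenzaldehyde F5. A branched-selective (γ) Suzuki–Miyaura coupling with 3-methylbut-2-enylboronic acid pinacol ester (Pd(OAc)2, a bulky dialkylbiarylphosphine chosen for γ-selectivity, aq. K3PO4, THF, 40 °C) puts the quaternary carbon on C5 and gives 2,4-dihydroxy-5-(2-methylbut-3-en-2-yl)benzaldehyde F6. TBSCl/imidazole silylates the non-chelated 4-OH to give 4-(TBSO)-2-hydroxy-5-(2-methylbut-3-en-2-yl)benzaldehyde F7. NaBH4 (MeOH, 0 °C) then gives 8.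

**Step 13 (Stille prenylation).** The allyl palladium intermediate may also couple at its tertiary end and give the 1,1-dimethylallyl isomer, and the bromide has two ortho substituents. The fallback sets out from 19 and comes back at 21. Stille coupling of 19 with allyltributylstannane (Pd(PPh3)4, DMF, 95 °C), where no regiochemical question arises, gives the 5-allyl aldehyde F8. Cross-metathesis with 2-methylbut-2-ene (second-generation Grubbs catalyst, C46H65Cl2N2PRu, CH2Cl2, 40 °C) turns allyl into prenyl and gives 21.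

## Further compounds

F1 | step 15 | 1-[(3S)-3-(tert-butyldimethylsilyloxy)-2,2-dimethyl-5-(3-methylbut-2-enyl)-8-(triisopropylsilyloxy)chroman-6-yl]ethanone | CC(=O)c1cc(O[Si](C(C)C)(C(C)C)C(C)C)c2c(c1CC=C(C)C)C[C@H](O[Si](C)(C)C(C)(C)C)C(C)(C)O2
F2 | step 15 | (E)-3-[4-(tert-butyldimethylsilyloxy)-2-hydroxy-5-(2-methylbut-3-en-2-yl)phenyl]-1-[(3S)-3-(tert-butyldimethylsilyloxy)-2,2-dimethyl-5-(3-methylbut-2-enyl)-8-(triisopropylsilyloxy)chroman-6-yl]prop-2-en-1-one | C=CC(C)(C)c1cc(/C=C/C(=O)c2cc(O[Si](C(C)C)(C(C)C)C(C)C)c3c(c2CC=C(C)C)C[C@H](O[Si](C)(C)C(C)(C)C)C(C)(C)O3)c(O)cc1O[Si](C)(C)C(C)(C)C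
F3 | step 15 | 3-[4-(tert-butyldimethylsilyloxy)-2-hydroxy-5-(2-methylbut-3-en-2-yl)phenyl]-1-[(3S)-3-(tert-butyldimethylsilyloxy)-2,2-dimethyl-5-(3-methylbut-2-enyl)-8-(triisopropylsilyloxy)chroman-6-yl]propan-1-one | C=CC(C)(C)c1cc(CCC(=O)c2cc(O[Si](C(C)C)(C(C)C)C(C)C)c3c(c2CC=C(C)C)C[C@H](O[Si](C)(C)C(C)(C)C)C(C)(C)O3)c(O)cc1O[Si](C)(C)C(C)(C)C
F4 | step 15 | (1S)-3-[4-(tert-butyldimethylsilyloxy)-2-hydroxy-5-(2-methylbut-3-en-2-yl)phenyl]-1-[(3S)-3-(tert-butyldimethylsilyloxy)-2,2-dimethyl-5-(3-methylbut-2-enyl)-8-(triisopropylsilyloxy)chroman-6-yl]propan-1-ol | C=CC(C)(C)c1cc(CC[C@H](O)c2cc(O[Si](C(C)C)(C(C)C)C(C)C)c3c(c2CC=C(C)C)C[C@H](O[Si](C)(C)C(C)(C)C)C(C)(C)O3)c(O)cc1O[Si](C)(C)C(C)(C)C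
F5 | step 3 | 5-bromo-2,4-dihydroxybenzaldehyde | O=Cc1cc(Br)c(O)cc1O
F6 | step 3 | 2,4-dihydroxy-5-(2-methylbut-3-en-2-yl)benzaldehyde | O=Cc1cc(C(C)(C)C=C)c(O)cc1O
F7 | step 3 | 4-(tert-butyldimethylsilyloxy)-2-hydroxy-5-(2-methylbut-3-en-2-yl)benzaldehyde | O=Cc1cc(C(C)(C)C=C)c(O[Si](C)(C)C(C)(C)C)cc1O
F8 | step 13 | (3S)-3-(tert-butyldimethylsilyloxy)-2,2-dimethyl-5-(prop-2-enyl)-8-(triisopropylsilyloxy)chroman-6-carbaldehyde | O=Cc1cc(O[Si](C(C)C)(C(C)C)C(C)C)c2c(c1CC=C)C[C@H](O[Si](C)(C)C(C)(C)C)C(C)(C)O2
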